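(The rate constants are assumed; the rest is arithmetic.)

You asked for a quick number and gave your hunch, so I reckoned first.

starting material 46 mM; second substrate 46.0 mM; enzyme 4.6 µM; time 10 min

- which holds at 10 min: what has brought the reaction to rest, or that it has not come to rest (it is still moving / no working catalyst is left / all of the starting material has reacted / forward and back rates have come level)
- amount of target at 10 min, in percent of the starting material charged

    starting material + enzyme ⇌ complex A (K1 = 9.6 M⁻¹, k1 = 79000 M⁻¹ s⁻¹)
    complex A → enzyme + target (k2 = 41 s⁻¹)
    second substrate + enzyme ⇌ complex B (K3 = 9.9 M⁻¹, k3 = 2.6 × 10⁵ M⁻¹ s⁻¹)
    complex B → enzyme + second product (k4 = 65 s⁻¹)
    2 second substrate → homo dimer (k5 = 0.11 M⁻¹ s⁻¹)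
    target ⇌ isomer of the product (K6 = 2.4, k6 = 0.0068 s⁻¹)

- a step written with two of one species runs at k times the square of its concentration and takes two of it each time
- the reaction counts as stopped when no species that holds the starting material changes by six tenths of a point or more over the second half of the time
- run time (flask): 10 min

1. In a one-step world the starting material would fade on a single clock, so I looked for that clock here.

2. Complex A fell back at 8230 s⁻¹, far faster than it went on to target at 41 s⁻¹, so I treated binding as an equilibrium.

3. I worked in powers of ten. A bound enzyme had 4.39 in the logarithm for its turnovers over the run, and the bound part of the starting material, with the enzyme wholly free, had −4.35. I called the product of binding constant, turnover constant, enzyme charge and time the enzyme passes: 1.09, the natural logarithm of the fall in starting material with the enzyme wholly free.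

4. The dimerisation half-life of the second substrate, 1.65 min, was shorter than the run, so I dropped that competitor. The starting material left a free enzyme share of 0.694. Decay was then pseudo-first-order, with 47.1% left, so I called the flask still moving.

5. The target–isomer exchange had a half-life of 1.20 min, short against the run, so I split the product by its equilibrium and added a lag for fresh arrivals. That gave me 19.9% target.

6. Your forecast said it is still moving with 21% target, a little above mine. Its grounds for the target were that “the target sits a bit above its equilibrium share”, and my lag put the target above that share too, so this did not tell our two numbers apart.

7. The flask gave it is still moving and 21.3% target.

In this flask the exchange half-life of 1.20 min was shorter than the starting material's half-life of 9.20 min from the passes, and at 10.0 min target was still made 1.27 times as fast as it was used up. In the neighbour flask with 0.0011 mM of enzyme the passes fell to 0.260, which put that half-life at 38.5 min, longer than the run, and that flask held 84.5% starting material and 6.44% target.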